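**Plan**
- Rings are lettered A to H along the chain, from the 2,4,6-trihydroxyphenoxy end (A) to the 3,4,5-trihydroxyphenoxy end (H). The molecule is achiral, so no stereocentre has to be set; all hydroxyls travel as methyl ethers.
- The retrosynthesis first cuts both ether C–O bonds of ring F. The ring F carbon that carries the middle hydroxyl is para to the carbon bonded to the ring E oxygen and ortho to the carbon bonded to the ring G oxygen, so it is drawn as a formyl carbon that activates two fluorides and is later returned to OH by Dakin oxidation.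
- The G–H phenol is cut at its one ether (bromoaldehyde etherification, then Dakin oxidation). The A–E pentamer phenol is cut at A–B, B–C, C–D and D–E, each ether paired with a formyl-to-hydroxyl change.
- Forward, the chain grows from ring E (outer oxygen as benzyl ether) to D, C, B and A, with the most crowded D–E ether made first on monomers; hydrogenolysis then frees the ring E phenol.
- The pentamer, 2,4-difluoro-6-methoxybenzaldehyde and the G–H phenol are united in one vessel; Dakin oxidation and cleavage of the twenty methyl ethers finish the synthesis.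

Key step: step 17

Remark: 3,4,5-trimethoxyphenol, 4-bromo-3,5-dimethoxybenzaldehyde, 3,4,5-trimethoxybenzaldehyde, 2-iodo-1,3,5-trimethoxybenzene and 3,5-difluorophenol are taken as purchasable; aryl formates and the Vilsmeier iminium salt are carried on without isolation.

**Route**

Step 1
Reactants: 1 3,4,5-trimethoxyphenol
Product: 2 5-(benzyloxy)-1,2,3-trimethoxybenzene
Conditions: BnBr, K2CO3, DMF, rt
Reagents that add atoms: benzyl bromide, BrCc1ccccc1
Why: Williamson ether synthesis on the phenoxide; the benzyl group marks the one oxygen (the later ring E–O–ring F oxygen) that must be freed in the presence of methyl ethers.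

Step 2
Reactants: 2 5-(benzyloxy)-1,2,3-trimethoxybenzene
Product: 4 6-(benzyloxy)-2,3,4-trimethoxybenzaldehyde, via aryl iminium chloride 3 (not isolated)
Conditions: POCl3, DMF, 0 to 70 °C; then aq NaOAc
Reagents that add atoms: N,N-dimethylformamide, CN(C)C=O; water, O
Why: Vilsmeier–Haack formylation of a tetraalkoxybenzene; the two free ring carbons are equivalent and each lies between OBn and OMe, so a single aldehyde should form, and the formyl group then deactivates the ring against a second attack.

Step 3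
Reactants: 4 6-(benzyloxy)-2,3,4-trimethoxybenzaldehyde
Product: 6 6-(benzyloxy)-2,3,4-trimethoxyphenol, via aryl formate 5 (not isolated)
Conditions: mCPBA, CH2Cl2, 0 °C to rt; then HCl (cat.), MeOH, rt
Reagents that add atoms: mCPBA (3-chloroperoxybenzoic acid), OOC(=O)c1cccc(Cl)c1
Why: Dakin-type Baeyer–Villiger oxidation; the electron-rich 2,6-dialkoxyaryl group migrates to give the formate, whose methanolysis should release the phenol with its hydroxyl between OBn and OMe (the inner oxygen of ring E).

Step 4
Reactants: 6 6-(benzyloxy)-2,3,4-trimethoxyphenol; 7 4-bromo-3,5-dimethoxybenzaldehyde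
Product: 8 4-[6-(benzyloxy)-2,3,4-trimethoxyphenoxy]-3,5-dimethoxybenzaldehyde (ring D–E aldehyde)
Conditions: CuI (0.2 equiv), picolinic acid (0.4 equiv), K3PO4, DMSO, 110 °C, Ar
Reagents that add atoms: none
Why: Ullmann-type copper-catalysed O-arylation of a phenoxide by an aryl bromide made electron-poor by its para formyl group, with the picolinate-ligated copper system that is used for ortho-substituted partners; this tetra-ortho-substituted ether is the most crowded of the seven and is therefore made first, on cheap monomers that can be used in excess.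

Step 5
Reactants: 8 ring D–E aldehyde
Product: 10 4-[6-(benzyloxy)-2,3,4-trimethoxyphenoxy]-3,5-dimethoxyphenol (ring D–E phenol), via ring D formate 9 (not isolated)
Conditions: mCPBA, CH2Cl2, 0 °C to rt; then HCl (cat.), MeOH, rt
Reagents that add atoms: mCPBA (3-chloroperoxybenzoic acid), OOC(=O)c1cccc(Cl)c1
Why: Dakin-type Baeyer–Villiger oxidation, as for 3,4,5-trialkoxybenzaldehydes; the para aryloxy group favours aryl over hydride migration, and the benzyl ether, methyl ethers and diaryl ether are inert to the peracid and to dilute methanolic acid.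

Step 6
Reactants: 11 3,4,5-trimethoxybenzaldehyde
Product: 12 2-bromo-3,4,5-trimethoxybenzaldehyde
Conditions: NBS, CHCl3, reflux
Reagents that add atoms: N-bromosuccinimide, O=C1CCC(=O)N1Br
Why: Electrophilic aromatic bromination; the two free positions are equivalent and activated by ortho and para methoxy groups, and the product is deactivated against a second bromination.

Step 7
Reactants: 10 ring D–E phenol; 12 2-bromo-3,4,5-trimethoxybenzaldehyde
Product: 13 2-{4-[6-(benzyloxy)-2,3,4-trimethoxyphenoxy]-3,5-dimethoxyphenoxy}-3,4,5-trimethoxybenzaldehyde (ring C–E aldehyde)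
Conditions: CuI (0.1 equiv), picolinic acid (0.2 equiv), K3PO4, DMSO, 90 °C, Ar
Reagents that add atoms: none
Why: Ullmann-type O-arylation in which the ortho formyl group assists activation of the C–Br bond; the hydroxyl of 10 has no ortho substituent, so this ether (ring D oxygen on the inner carbon of ring C) should form readily.

Step 8
Reactants: 13 ring C–E aldehyde
Product: 15 2-{4-[6-(benzyloxy)-2,3,4-trimethoxyphenoxy]-3,5-dimethoxyphenoxy}-3,4,5-trimethoxyphenol (ring C–E phenol), via ring C formate 14 (not isolated)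
Conditions: mCPBA, CH2Cl2, 0 °C to rt; then HCl (cat.), MeOH, rt
Reagents that add atoms: mCPBA (3-chloroperoxybenzoic acid), OOC(=O)c1cccc(Cl)c1
Why: Dakin-type Baeyer–Villiger oxidation of an ortho-aryloxy, para-methoxy benzaldehyde, a standard way from 2-aryloxybenzaldehydes to 2-aryloxyphenols; it places the free hydroxyl on the outer carbon of ring C.

Step 9
Reactants: 15 ring C–E phenol; 7 4-bromo-3,5-dimethoxybenzaldehyde
Product: 16 4-(2-{4-[6-(benzyloxy)-2,3,4-trimethoxyphenoxy]-3,5-dimethoxyphenoxy}-3,4,5-trimethoxyphenoxy)-3,5-dimethoxybenzaldehyde (ring B–E aldehyde)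
Conditions: CuI (0.2 equiv), picolinic acid (0.4 equiv), K3PO4, DMSO, 110 °C, Ar
Reagents that add atoms: none
Why: Ullmann-type O-arylation with the same para-formyl-activated bromide as in step 4; here the phenol has one ortho substituent, so this tri-ortho-substituted ether is less demanding than the one already made.

Step 10
Reactants: 16 ring B–E aldehyde
Product: 18 ring B–E phenol (16 with OH in place of CHO on ring B), via ring B formate 17 (not isolated)
Conditions: mCPBA, CH2Cl2, 0 °C to rt; then HCl (cat.), MeOH, rt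
Reagents that add atoms: mCPBA (3-chloroperoxybenzoic acid), OOC(=O)c1cccc(Cl)c1
Why: Dakin-type Baeyer–Villiger oxidation, the same transformation as in step 5 on the same 4-aryloxy-3,5-dimethoxybenzaldehyde unit.

Step 11
Reactants: 18 ring B–E phenol; 19 2-iodo-1,3,5-trimethoxybenzene
Product: 20 ring A–E pentamer benzyl ether (18 carrying a 2,4,6-trimethoxyphenyl group on its phenolic oxygen)
Conditions: CuI (0.2 equiv), picolinic acid (0.4 equiv), K3PO4, DMSO, 100 °C, Ar; 19 in excess
Reagents that add atoms: none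
Why: Ullmann-type O-arylation of an unhindered, electron-rich phenol with an aryl iodide; ring A cannot carry an activating group for addition–elimination, so it is attached by copper catalysis, the usual way to 2,4,6-trimethoxyphenyl ethers.

Step 12
Reactants: 20 ring A–E pentamer benzyl ether
Product: 21 ring A–E pentamer phenol (free hydroxyl on ring E ortho to the ring D oxygen)
Conditions: H2 (1 atm), Pd/C, EtOAc/MeOH, rt
Reagents that add atoms: none
Why: Hydrogenolysis of a benzyl aryl ether; methyl and diaryl ethers are untouched and no reducible group is left in the molecule.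

Step 13
Reactants: 1 3,4,5-trimethoxyphenol; 12 2-bromo-3,4,5-trimethoxybenzaldehyde
Product: 22 3,4,5-trimethoxy-2-(3,4,5-trimethoxyphenoxy)benzaldehyde (ring G–H aldehyde)
Conditions: CuI (0.1 equiv), picolinic acid (0.2 equiv), K3PO4, DMSO, 90 °C, Ar
Reagents that add atoms: none
Why: Ullmann-type O-arylation of an unhindered phenol by an ortho-formyl aryl bromide, the same bond type as in step 7.

Step 14
Reactants: 22 ring G–H aldehyde
Product: 24 3,4,5-trimethoxy-2-(3,4,5-trimethoxyphenoxy)phenol (ring G–H phenol), via ring G formate 23 (not isolated)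
Conditions: mCPBA, CH2Cl2, 0 °C to rt; then HCl (cat.), MeOH, rt
Reagents that add atoms: mCPBA (3-chloroperoxybenzoic acid), OOC(=O)c1cccc(Cl)c1
Why: Dakin-type Baeyer–Villiger oxidation of a 2-aryloxybenzaldehyde, as in step 8.

Step 15
Reactants: 25 3,5-difluorophenol
Product: 27 2,4-difluoro-6-hydroxybenzaldehyde, via 3,5-difluoro-2-(hydroxymethyl)phenol 26 (not isolated)
Conditions: MgCl2, Et3N, (CH2O)n, MeCN, reflux; then aq HCl
Reagents that add atoms: paraformaldehyde (formaldehyde), C=O
Why: Magnesium-mediated ortho-formylation (Casnati–Skattebøl); the magnesium phenoxide delivers formaldehyde only to the carbon beside oxygen, and the benzylic alkoxide is oxidised by hydride transfer to a second formaldehyde, so the carbon between the two fluorines stays free.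

Step 16
Reactants: 27 2,4-difluoro-6-hydroxybenzaldehyde
Product: 28 2,4-difluoro-6-methoxybenzaldehyde
Conditions: MeI, K2CO3, DMF, rt
Reagents that add atoms: iodomethane, CI
Why: Williamson O-methylation of the salicylaldehyde phenoxide; at room temperature carbonate should not displace the aryl fluorides.

Step 17
Reactants: 21 ring A–E pentamer phenol; 28 2,4-difluoro-6-methoxybenzaldehyde; 24 ring G–H phenol
Product: 30 permethylated octamer aldehyde (ring F = 2-methoxybenzaldehyde bearing the oxygen of 21 at C4 and the oxygen of 24 at C6), via para-substituted monofluoride 29 (not isolated)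
Conditions: K2CO3, DMSO, 21 (1.0 equiv) and 28 (1.05 equiv), 45 °C; then 24 (1.3 equiv), 100 °C
Reagents that add atoms: none
Why: In each of the two events a phenoxide oxygen attacks a fluorine-bearing ring carbon, the charge of the resulting cyclohexadienyl (Meisenheimer) anion is taken up by the formyl group, and loss of fluoride restores the arene. The closest known reaction type is the stepwise addition–elimination of phenoxides on 2,4-difluorobenzaldehydes, para fluoride first and ortho fluoride second. No ring is closed and no stereocentre is formed; the step makes the two C–O bonds of ring F and joins five, one and two rings in one vessel. The selectivity needed is para before ortho and one pentamer per hub: the phenoxide of 21 carries a bulky ortho aryloxy group and should prefer the open para carbon over the fluoride wedged beside the formyl group, and in DMSO the potassium ion is solvated so that carbonyl-directed ortho delivery is not favoured. After the first substitution the para aryloxy donor lowers the reactivity of 29, so its remaining fluoride should react only on heating with the cheaper phenol 24 used in excess, which also keeps a second molecule of 21 from adding.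

Step 18
Reactants: 30 permethylated octamer aldehyde
Product: 32 octamer phenol (30 with OH in place of CHO on ring F; twenty methyl ethers), via ring F formate 31 (not isolated)
Conditions: mCPBA (1.2 equiv), CH2Cl2, 0 °C to rt; then HCl (cat.), MeOH, rt
Reagents that add atoms: mCPBA (3-chloroperoxybenzoic acid), OOC(=O)c1cccc(Cl)c1
Why: Dakin-type Baeyer–Villiger oxidation of a 2,4,6-trioxygenated benzaldehyde, the most reactive substrate class for aryl migration, so a small excess of peracid at low temperature should spare the other electron-rich rings.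

Step 19
Reactants: 32 octamer phenol
Product: 33 CNP0309601.0 (henicosahydroxy octamer, target)
Conditions: BBr3 (excess), CH2Cl2, −78 °C to rt, Ar; then MeOH, H2O
Reagents that add atoms: none
Why: Lewis-acid cleavage of aryl methyl ethers by BBr3 (bromide attacks the methyl group of the boron-complexed ether); diaryl ether bonds are not cleaved under these conditions, and hydrolysis of the aryl borates on work-up should give the free polyphenol.

**Compound list**

1 | 3,4,5-trimethoxyphenol | COc1cc(O)cc(OC)c1OC | starting material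
2 | 5-(benzyloxy)-1,2,3-trimethoxybenzene | COc1cc(OCc2ccccc2)cc(OC)c1OC | intermediate
3 | N-[6-(benzyloxy)-2,3,4-trimethoxybenzylidene]-N-methylmethanaminium chloride | C[N+](C)=Cc1c(OCc2ccccc2)cc(OC)c(OC)c1OC.[Cl-] | intermediate
4 | 6-(benzyloxy)-2,3,4-trimethoxybenzaldehyde | O=Cc1c(OCc2ccccc2)cc(OC)c(OC)c1OC | intermediate
5 | 6-(benzyloxy)-2,3,4-trimethoxyphenyl formate | O=COc1c(OCc2ccccc2)cc(OC)c(OC)c1OC | intermediate
6 | 6-(benzyloxy)-2,3,4-trimethoxyphenol | Oc1c(OCc2ccccc2)cc(OC)c(OC)c1OC | intermediate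
7 | 4-bromo-3,5-dimethoxybenzaldehyde | COc1cc(C=O)cc(OC)c1Br | starting material
8 | 4-[6-(benzyloxy)-2,3,4-trimethoxyphenoxy]-3,5-dimethoxybenzaldehyde | COc1cc(C=O)cc(OC)c1Oc1c(OCc2ccccc2)cc(OC)c(OC)c1OC | intermediate
9 | 4-[6-(benzyloxy)-2,3,4-trimethoxyphenoxy]-3,5-dimethoxyphenyl formate | COc1cc(OC=O)cc(OC)c1Oc1c(OCc2ccccc2)cc(OC)c(OC)c1OC | intermediate
10 | 4-[6-(benzyloxy)-2,3,4-trimethoxyphenoxy]-3,5-dimethoxyphenol | COc1cc(O)cc(OC)c1Oc1c(OCc2ccccc2)cc(OC)c(OC)c1OC | intermediate
11 | 3,4,5-trimethoxybenzaldehyde | COc1cc(C=O)cc(OC)c1OC | starting material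
12 | 2-bromo-3,4,5-trimethoxybenzaldehyde | COc1cc(C=O)c(Br)c(OC)c1OC | intermediate
13 | 2-{4-[6-(benzyloxy)-2,3,4-trimethoxyphenoxy]-3,5-dimethoxyphenoxy}-3,4,5-trimethoxybenzaldehyde | COc1cc(C=O)c(Oc2cc(OC)c(Oc3c(OCc4ccccc4)cc(OC)c(OC)c3OC)c(OC)c2)c(OC)c1OC | intermediate
14 | 2-{4-[6-(benzyloxy)-2,3,4-trimethoxyphenoxy]-3,5-dimethoxyphenoxy}-3,4,5-trimethoxyphenyl formate | COc1cc(OC=O)c(Oc2cc(OC)c(Oc3c(OCc4ccccc4)cc(OC)c(OC)c3OC)c(OC)c2)c(OC)c1OC | intermediate
15 | 2-{4-[6-(benzyloxy)-2,3,4-trimethoxyphenoxy]-3,5-dimethoxyphenoxy}-3,4,5-trimethoxyphenol | COc1cc(O)c(Oc2cc(OC)c(Oc3c(OCc4ccccc4)cc(OC)c(OC)c3OC)c(OC)c2)c(OC)c1OC | intermediate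
16 | ring B–E aldehyde: 4-(2-{4-[6-(benzyloxy)-2,3,4-trimethoxyphenoxy]-3,5-dimethoxyphenoxy}-3,4,5-trimethoxyphenoxy)-3,5-dimethoxybenzaldehyde | COc1cc(C=O)cc(OC)c1Oc1cc(OC)c(OC)c(OC)c1Oc1cc(OC)c(Oc2c(OCc3ccccc3)cc(OC)c(OC)c2OC)c(OC)c1 | intermediate
17 | ring B–E formate: formate ester of 18 | COc1cc(OC=O)cc(OC)c1Oc1cc(OC)c(OC)c(OC)c1Oc1cc(OC)c(Oc2c(OCc3ccccc3)cc(OC)c(OC)c2OC)c(OC)c1 | intermediate
18 | ring B–E phenol: 4-(2-{4-[6-(benzyloxy)-2,3,4-trimethoxyphenoxy]-3,5-dimethoxyphenoxy}-3,4,5-trimethoxyphenoxy)-3,5-dimethoxyphenol | COc1cc(O)cc(OC)c1Oc1cc(OC)c(OC)c(OC)c1Oc1cc(OC)c(Oc2c(OCc3ccccc3)cc(OC)c(OC)c2OC)c(OC)c1 | intermediate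
19 | 2-iodo-1,3,5-trimethoxybenzene | COc1cc(OC)c(I)c(OC)c1 | starting material
20 | ring A–E pentamer benzyl ether: 2,4,6-trimethoxyphenyl ether of 18 | COc1cc(OC)c(Oc2cc(OC)c(Oc3cc(OC)c(OC)c(OC)c3Oc3cc(OC)c(Oc4c(OCc5ccccc5)cc(OC)c(OC)c4OC)c(OC)c3)c(OC)c2)c(OC)c1 | intermediate
21 | ring A–E pentamer phenol: 20 with OH in place of OBn on ring E | COc1cc(OC)c(Oc2cc(OC)c(Oc3cc(OC)c(OC)c(OC)c3Oc3cc(OC)c(Oc4c(O)cc(OC)c(OC)c4OC)c(OC)c3)c(OC)c2)c(OC)c1 | intermediate
22 | 3,4,5-trimethoxy-2-(3,4,5-trimethoxyphenoxy)benzaldehyde | COc1cc(C=O)c(Oc2cc(OC)c(OC)c(OC)c2)c(OC)c1OC | intermediate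
23 | 3,4,5-trimethoxy-2-(3,4,5-trimethoxyphenoxy)phenyl formate | COc1cc(OC=O)c(Oc2cc(OC)c(OC)c(OC)c2)c(OC)c1OC | intermediate
24 | 3,4,5-trimethoxy-2-(3,4,5-trimethoxyphenoxy)phenol | COc1cc(O)c(Oc2cc(OC)c(OC)c(OC)c2)c(OC)c1OC | intermediate
25 | 3,5-difluorophenol | Oc1cc(F)cc(F)c1 | starting material
26 | 3,5-difluoro-2-(hydroxymethyl)phenol | OCc1c(O)cc(F)cc1F | intermediate
27 | 2,4-difluoro-6-hydroxybenzaldehyde | O=Cc1c(O)cc(F)cc1F | intermediate
28 | 2,4-difluoro-6-methoxybenzaldehyde | COc1cc(F)cc(F)c1C=O | intermediate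
29 | 2-fluoro-6-methoxybenzaldehyde carrying at C4 the aryloxy group of 21 | COc1cc(OC)c(Oc2cc(OC)c(Oc3cc(OC)c(OC)c(OC)c3Oc3cc(OC)c(Oc4c(Oc5cc(OC)c(C=O)c(F)c5)cc(OC)c(OC)c4OC)c(OC)c3)c(OC)c2)c(OC)c1 | intermediate
30 | permethylated octamer aldehyde (formyl on ring F between OMe and the ring G oxygen) | COc1cc(OC)c(Oc2cc(OC)c(Oc3cc(OC)c(OC)c(OC)c3Oc3cc(OC)c(Oc4c(Oc5cc(OC)c(C=O)c(Oc6cc(OC)c(OC)c(OC)c6Oc6cc(OC)c(OC)c(OC)c6)c5)cc(OC)c(OC)c4OC)c(OC)c3)c(OC)c2)c(OC)c1 | intermediate
31 | octamer ring F formate (OCHO in place of CHO in 30) | COc1cc(OC)c(Oc2cc(OC)c(Oc3cc(OC)c(OC)c(OC)c3Oc3cc(OC)c(Oc4c(Oc5cc(OC)c(OC=O)c(Oc6cc(OC)c(OC)c(OC)c6Oc6cc(OC)c(OC)c(OC)c6)c5)cc(OC)c(OC)c4OC)c(OC)c3)c(OC)c2)c(OC)c1 | intermediate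
32 | octamer phenol (OH in place of CHO in 30; icosa-O-methyl ether of the target) | COc1cc(OC)c(Oc2cc(OC)c(Oc3cc(OC)c(OC)c(OC)c3Oc3cc(OC)c(Oc4c(Oc5cc(OC)c(O)c(Oc6cc(OC)c(OC)c(OC)c6Oc6cc(OC)c(OC)c(OC)c6)c5)cc(OC)c(OC)c4OC)c(OC)c3)c(OC)c2)c(OC)c1 | intermediate
33 | CNP0309601.0 | Oc1cc(O)c(Oc2cc(O)c(Oc3cc(O)c(O)c(O)c3Oc3cc(O)c(Oc4c(Oc5cc(O)c(O)c(Oc6cc(O)c(O)c(O)c6Oc6cc(O)c(O)c(O)c6)c5)cc(O)c(O)c4O)c(O)c3)c(O)c2)c(O)c1 | target

**Step count**

Total step count: 19.
Longest linear sequence: 14 steps (steps 1–5, 7–12 and 17–19).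

**Steps most likely to fail**

1. Step 4. Both the oxygen and the carbon that must be joined carry two ortho substituents, so the copper-mediated C–O bond formation may stall; the phenol would then be recovered or oxidised and the bromide reduced. The fallback replaces copper catalysis by an uncatalysed addition–elimination on the corresponding fluoride, which is less sensitive to ortho crowding because the attacked carbon becomes tetrahedral. It sets out from 7 and 6 and returns at 8. Acetalisation of 7 with ethane-1,2-diol (TsOH, toluene, reflux) would give 2-(4-bromo-3,5-dimethoxyphenyl)-1,3-dioxolane F1. Bromine–lithium exchange (n-BuLi, THF, −78 °C) would give [4-(1,3-dioxolan-2-yl)-2,6-dimethoxyphenyl]lithium F2, which is fluorinated in the same flask with NFSI to 2-(4-fluoro-3,5-dimethoxyphenyl)-1,3-dioxolane F3. Aqueous HCl in THF would release 4-fluoro-3,5-dimethoxybenzaldehyde F4, and heating F4 with 6 and Cs2CO3 in DMSO at 120 °C should give 8. The same fluoride could also replace 7 in step 9.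

2. Step 17. The first phenoxide may attack the ortho fluoride in competition with the para fluoride, or a second molecule of 21 may displace the remaining fluoride, which would give regioisomeric and doubly pentamer-substituted ethers. The fallback gives the two positions different leaving groups, so that the position of each ether is fixed by the reagent and not by relative rates. It sets out from 24 and 21 and returns at 30. Commercial 4-bromo-2,6-difluorobenzaldehyde with one equivalent of NaOMe (MeOH/THF, 0 °C) would give 4-bromo-2-fluoro-6-methoxybenzaldehyde F5. Its only fluoride is displaced by 24 (K2CO3, DMSO, 90 °C) to give 4-bromo-2-methoxy-6-[3,4,5-trimethoxy-2-(3,4,5-trimethoxyphenoxy)phenoxy]benzaldehyde F6. Ullmann-type coupling of the para bromide of F6 with 21 (CuI, picolinic acid, K3PO4, DMSO, 100 °C) should then give 30.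

3. Step 19. Cleavage of twenty methyl ethers may stop short when partly demethylated borates precipitate, and the free polyphenol may oxidise in air during isolation. The fallback isolates the product through its peracetate; it sets out from 32 and returns at 33. After the BBr3 treatment and methanol quench the crude material is acetylated at once (Ac2O, pyridine, DMAP, rt) to the henicosaacetate of the target F7. F7 is stable to air and to chromatography, so under-demethylated material can be separated and resubmitted. Deacetylation under argon (NaOMe cat., degassed MeOH, 0 °C; then acidic ion-exchange resin) should return 33.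

**Further compounds**

F1 | step 4 | 2-(4-bromo-3,5-dimethoxyphenyl)-1,3-dioxolane | COc1cc(C2OCCO2)cc(OC)c1Br
F2 | step 4 | [4-(1,3-dioxolan-2-yl)-2,6-dimethoxyphenyl]lithium | [Li]c1c(OC)cc(C2OCCO2)cc1OC
F3 | step 4 | 2-(4-fluoro-3,5-dimethoxyphenyl)-1,3-dioxolane | COc1cc(C2OCCO2)cc(OC)c1F
F4 | step 4 | 4-fluoro-3,5-dimethoxybenzaldehyde | COc1cc(C=O)cc(OC)c1F
F5 | step 17 | 4-bromo-2-fluoro-6-methoxybenzaldehyde | COc1cc(Br)cc(F)c1C=O
F6 | step 17 | 4-bromo-2-methoxy-6-[3,4,5-trimethoxy-2-(3,4,5-trimethoxyphenoxy)phenoxy]benzaldehyde | COc1cc(Br)cc(Oc2cc(OC)c(OC)c(OC)c2Oc2cc(OC)c(OC)c(OC)c2)c1C=O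
F7 | step 19 | henicosa-O-acetate of 33 | CC(=O)Oc1cc(OC(C)=O)c(Oc2cc(OC(C)=O)c(Oc3cc(OC(C)=O)c(OC(C)=O)c(OC(C)=O)c3Oc3cc(OC(C)=O)c(Oc4c(Oc5cc(OC(C)=O)c(OC(C)=O)c(Oc6cc(OC(C)=O)c(OC(C)=O)c(OC(C)=O)c6Oc6cc(OC(C)=O)c(OC(C)=O)c(OC(C)=O)c6)c5)cc(OC(C)=O)c(OC(C)=O)c4OC(C)=O)c(OC(C)=O)c3)c(OC(C)=O)c2)c(OC(C)=O)c1
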